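The C19 side chain is cut at its unactivated C9'–C10' methylene–methylene bond, eight CH2 groups from ring carbon C5 and five from the C16'=C17' E-olefin. One Pd-catalysed sp3–sp3 Suzuki–Miyaura coupling joins B-[(E)-dec-7-enyl]-9-BBN, made by terminal-selective hydroboration of (E)-deca-1,7-diene, to a primary bromide that carries the complete ring in masked form: C1 ketone as dimethyl ketal, C5 carbinol and C6 methylene as a cis-epoxide syn to the C4 hydroxyl. Both coupling carbons are primary and remote, so no protecting group is needed. Ketal hydrolysis and SmI2 cleavage of the epoxy enone then unveil the base-labile cis-4,5-dihydroxy enone last.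

Key step: step 7

Numbering used below: ring atoms C1–C6 as in the target (C1 = C=O, C4 = CHOH, C5 = C(OH)R); side chain C1'–C19' counted from the ring.

Assumption: in step 2 the sense of induction follows the usual CBS model with the 2-bromovinyl flank of 2 as the large group; if the dienol should turn out to be the (S)-enantiomer, the (R)-catalyst is used and nothing else changes.

Step 1
Reactants: 1 2-bromo-4-methoxyphenol
Product: 2 2-bromo-4,4-dimethoxycyclohexa-2,5-dien-1-one
Conditions: PhI(OAc)2 (1.1 equiv), MeOH, 0 °C → rt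
Reagents that add atoms: methanol, CO
Why: Hypervalent-iodine oxidative dearomatisation of a 4-methoxyphenol; methanol traps the oxidised ring at C4 para to the oxygen and gives the quinone monoketal.

Step 2
Reactants: 2 2-bromo-4,4-dimethoxycyclohexa-2,5-dien-1-one
Product: 3 (R)-2-bromo-4,4-dimethoxycyclohexa-2,5-dien-1-ol
Conditions: (S)-Me-CBS (20 mol%), catecholborane (1.5 equiv), toluene/CH2Cl2, −78 °C; MeOH quench, aq. NaOH wash, Et3N-treated silica
Reagents that add atoms: none
Why: Corey–Bakshi–Shibata reduction of an α-bromo enone; the bromovinyl flank acts as the large group and the unsubstituted vinylene as the small one, so the catalyst should deliver hydride to one face and set the future C4 carbinol as R, while the base-only work-up avoids loss of methanol and re-aromatisation.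

Step 3
Reactants: 3 (R)-2-bromo-4,4-dimethoxycyclohexa-2,5-dien-1-ol; 4 9-bromonon-1-ene
Product: 6 (R)-2-(9-bromononyl)-4,4-dimethoxycyclohexa-2,5-dien-1-ol, via 9-(9-bromononyl)-9-borabicyclo[3.3.1]nonane 5 (not isolated)
Conditions: 4, 9-BBN, THF, 0 °C → rt; then 3, PdCl2(dppf) (5 mol%), AsPh3, Cs2CO3, DMF/THF/H2O, rt → 40 °C
Reagents that add atoms: none
Why: B-alkyl Suzuki–Miyaura coupling (sp2–sp3); 9-BBN hydroborates the terminal olefin of 4 anti-Markovnikov, and Pd(dppf) inserts only into the vinylic C–Br bond of 3, not into the primary alkyl bromide, so the C5–C1' bond forms without touching the carbinol centre.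

Step 4
Reactants: 6 (R)-2-(9-bromononyl)-4,4-dimethoxycyclohexa-2,5-dien-1-ol
Product: 7 (1R,2R,6R)-1-(9-bromononyl)-5,5-dimethoxy-7-oxabicyclo[4.1.0]hept-3-en-2-ol
Conditions: VO(acac)2 (5 mol%), t-BuOOH (1.1 equiv, in decane), CH2Cl2, 0 °C
Reagents that add atoms: tert-butyl hydroperoxide, CC(C)(C)OO
Why: Vanadium-catalysed hydroxyl-directed epoxidation of an allylic alcohol; the alkoxide-bound peroxide should deliver oxygen syn to the C4 hydroxyl and to the more nucleophilic trisubstituted olefin, which sets the C5–O bond cis to C4–OH.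

Step 5
Reactants: 8 (E)-hex-3-en-1-ol
Product: 9 (E)-hex-3-en-1-yl 4-methylbenzenesulfonate
Conditions: TsCl, pyridine, CH2Cl2, 0 °C → rt
Reagents that add atoms: 4-toluenesulfonyl chloride, Cc1ccc(cc1)S(Cl)(=O)=O
Why: Sulfonylation of a primary alcohol; the E-olefin is not involved.

Step 6
Reactants: 9 (E)-hex-3-en-1-yl 4-methylbenzenesulfonate; 10 but-3-en-1-ylmagnesium bromide
Product: 11 (E)-deca-1,7-diene
Conditions: Li2CuCl4 (3 mol%), THF, −78 °C → rt
Reagents that add atoms: none
Why: Copper-catalysed sp3–sp3 cross-coupling of a primary tosylate with a primary Grignard reagent; the olefin geometry is not touched.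

Step 7
Reactants: 11 (E)-deca-1,7-diene; 7 (1R,2R,6R)-1-(9-bromononyl)-5,5-dimethoxy-7-oxabicyclo[4.1.0]hept-3-en-2-ol
Product: 13 (1R,2R,6R)-5,5-dimethoxy-1-[(E)-nonadec-16-en-1-yl]-7-oxabicyclo[4.1.0]hept-3-en-2-ol, via 9-[(E)-dec-7-en-1-yl]-9-borabicyclo[3.3.1]nonane 12 (not isolated)
Conditions: 11 (1.5 equiv), 9-BBN (1.4 equiv), THF, rt; then 7, Pd(OAc)2 (4 mol%), PCy3 (8 mol%), K3PO4·H2O (1.5 equiv), THF, rt
Reagents that add atoms: none
Why: 9-BBN adds anti-Markovnikov to the monosubstituted C1=C2 olefin of 11 much faster than to its internal E-olefin, so boron ends up on the future C10' and the future C16'=C17' bond is carried through untouched. Electron-rich Pd(0)/PCy3 then inserts into the primary C9'–Br bond of 7 (SN2-type oxidative addition), the base-activated borate transfers its primary alkyl group to palladium, and reductive elimination forms the C9'–C10' bond. The closest known reaction type is the B-alkyl sp3–sp3 Suzuki–Miyaura coupling of primary alkyl bromides that carry β-hydrogens with alkyl-9-BBN reagents under Pd(OAc)2/PCy3/K3PO4·H2O. No ring is closed and no stereocentre is formed or touched. The step needs cross-coupling to outrun β-hydride elimination of the alkylpalladium intermediate, which the bulky, strongly donating PCy3 and the unhindered primary–primary pairing secure. It also needs chemoselectivity for C–Br over the epoxide, the allylic ketal and the free C4 hydroxyl, which the mild hydrated phosphate base at room temperature and the eight-methylene distance of C9' from the ring secure.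

Step 8
Reactants: 13 (1R,2R,6R)-5,5-dimethoxy-1-[(E)-nonadec-16-en-1-yl]-7-oxabicyclo[4.1.0]hept-3-en-2-ol
Product: 14 (1R,5R,6R)-5-hydroxy-6-[(E)-nonadec-16-en-1-yl]-7-oxabicyclo[4.1.0]hept-3-en-2-one
Conditions: PPTS (0.1 equiv), acetone/H2O (10:1), rt
Reagents that add atoms: water, O
Why: Mild acid hydrolysis of an allylic dimethyl ketal to the enone; the ketal ionises far more readily than the epoxide opens, and once the ketone exists the epoxide is an acid-deactivated α,β-epoxy ketone.

Step 9
Reactants: 14 (1R,5R,6R)-5-hydroxy-6-[(E)-nonadec-16-en-1-yl]-7-oxabicyclo[4.1.0]hept-3-en-2-one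
Product: 15 (4R,5S)-4,5-dihydroxy-5-[(E)-nonadec-16-en-1-yl]cyclohex-2-en-1-one
Conditions: SmI2 (2.2 equiv), THF/MeOH (4:1), −90 °C; pH 7 phosphate buffer quench at −78 °C
Reagents that add atoms: none
Why: SmI2 reductive opening of an α,β-epoxy ketone; the ketyl cleaves the Cα–O bond at C6 and methanol protonates the samarium enolate, so C6 becomes CH2 while the C5–O bond and its configuration from step 4 are kept, giving the cis-4,5-diol; low temperature and a buffered quench should prevent β-elimination.

Compound list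
1 | 2-bromo-4-methoxyphenol | COc1ccc(O)c(Br)c1 | starting material
2 | 2-bromo-4,4-dimethoxycyclohexa-2,5-dien-1-one | COC1(OC)C=CC(=O)C(Br)=C1 | intermediate
3 | (R)-2-bromo-4,4-dimethoxycyclohexa-2,5-dien-1-ol | O[C@H]1C(Br)=CC(OC)(OC)C=C1 | intermediate
4 | 9-bromonon-1-ene | C=CCCCCCCCBr | starting material
5 | 9-(9-bromononyl)-9-borabicyclo[3.3.1]nonane | BrCCCCCCCCCB1C2CCCC1CCC2 | intermediate
6 | (R)-2-(9-bromononyl)-4,4-dimethoxycyclohexa-2,5-dien-1-ol | O[C@H]1C(CCCCCCCCCBr)=CC(OC)(OC)C=C1 | intermediate
7 | (1R,2R,6R)-1-(9-bromononyl)-5,5-dimethoxy-7-oxabicyclo[4.1.0]hept-3-en-2-ol | O[C@@H]1C=CC(OC)(OC)[C@@H]2O[C@]12CCCCCCCCCBr | intermediate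
8 | (E)-hex-3-en-1-ol | CC/C=C/CCO | starting material
9 | (E)-hex-3-en-1-yl 4-methylbenzenesulfonate | CC/C=C/CCOS(=O)(=O)c1ccc(C)cc1 | intermediate
10 | but-3-en-1-ylmagnesium bromide | C=CCC[Mg]Br | starting material
11 | (E)-deca-1,7-diene | CC/C=C/CCCCC=C | intermediate
12 | 9-[(E)-dec-7-en-1-yl]-9-borabicyclo[3.3.1]nonane | CC/C=C/CCCCCCB1C2CCCC1CCC2 | intermediate
13 | (1R,2R,6R)-5,5-dimethoxy-1-[(E)-nonadec-16-en-1-yl]-7-oxabicyclo[4.1.0]hept-3-en-2-ol | O[C@@H]1C=CC(OC)(OC)[C@@H]2O[C@]12CCCCCCCCCCCCCCC/C=C/CC | intermediate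
14 | (1R,5R,6R)-5-hydroxy-6-[(E)-nonadec-16-en-1-yl]-7-oxabicyclo[4.1.0]hept-3-en-2-one | O[C@@H]1C=CC(=O)[C@@H]2O[C@]12CCCCCCCCCCCCCCC/C=C/CC | intermediate
15 | (4R,5S)-4,5-dihydroxy-5-[(E)-nonadec-16-en-1-yl]cyclohex-2-en-1-one | CC/C=C/CCCCCCCCCCCCCCC[C@]1(O)CC(=O)C=C[C@H]1O | target

Total step count: 9
Longest linear sequence: 7 steps (steps 1, 2, 3, 4, 7, 8, 9)

Steps most likely to fail

1. Step 2. The catalyst may discriminate poorly between the bromovinyl and the unsubstituted vinyl flank, and the dienol may lose methanol and re-aromatise during quench or purification. The fallback sets out from 2 and comes back at 3. DIBAL-H (CH2Cl2, −78 °C) should reduce 2 to racemic 2-bromo-4,4-dimethoxycyclohexa-2,5-dien-1-ol F1. A lipase-catalysed kinetic resolution (Burkholderia cepacia lipase, vinyl acetate, MTBE, rt) should then acylate the (R)-alcohol, by the usual secondary-alcohol preference of this enzyme, to (R)-2-bromo-4,4-dimethoxycyclohexa-2,5-dien-1-yl acetate F2. F2 is separated from the slow-reacting (S)-alcohol and methanolysed (K2CO3, MeOH, 0 °C) to 3.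

2. Step 4. Oxygen may be transferred to the disubstituted ring olefin, the bis-allylic carbinol may be oxidised back to the dienone, or the Lewis-acidic vanadium may trigger aromatisation of the dienol ketal. The fallback sets out from 6 and comes back at 15. Hydrogen-bond-directed syn-dihydroxylation with stoichiometric OsO4·TMEDA (CH2Cl2, −78 °C; ethylenediamine work-up) is base-buffered and should give the all-cis triol (1R,2R,3R)-2-(9-bromononyl)-6,6-dimethoxycyclohex-4-ene-1,2,3-triol F3. Coupling of F3 with 12 under the conditions of step 7 should give (1R,2R,3R)-6,6-dimethoxy-2-[(E)-nonadec-16-en-1-yl]cyclohex-4-ene-1,2,3-triol F4. PPTS in acetone/H2O should then give (4R,5R,6R)-4,5,6-trihydroxy-5-[(E)-nonadec-16-en-1-yl]cyclohex-2-en-1-one F5. SmI2 (THF/MeOH, −78 °C) finally removes the α-hydroxyl at C6 (reductive cleavage of an α-hydroxy ketone) to give 15.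

3. Step 9. The enone may be over-reduced, or the samarium aldolate may undergo β-elimination followed by aromatisation to the alkylhydroquinone. The fallback sets out from 13 and comes back at 15; it opens the epoxide before the ketone exists. LiAlH4 (THF, 0 °C → rt) should attack the only SN2-accessible epoxide carbon (secondary C6) and give (1S,2R)-5,5-dimethoxy-1-[(E)-nonadec-16-en-1-yl]cyclohex-3-ene-1,2-diol F6. PPTS in acetone/H2O (rt) then releases 15 directly, so that 14 and the SmI2 step are bypassed.

Further compounds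
F1 | step 2 | rac-2-bromo-4,4-dimethoxycyclohexa-2,5-dien-1-ol | OC1C(Br)=CC(OC)(OC)C=C1
F2 | step 2 | (R)-2-bromo-4,4-dimethoxycyclohexa-2,5-dien-1-yl acetate | CC(=O)O[C@H]1C(Br)=CC(OC)(OC)C=C1
F3 | step 4 | (1R,2R,3R)-2-(9-bromononyl)-6,6-dimethoxycyclohex-4-ene-1,2,3-triol | O[C@@H]1C=CC(OC)(OC)[C@H](O)[C@@]1(O)CCCCCCCCCBr
F4 | step 4 | (1R,2R,3R)-6,6-dimethoxy-2-[(E)-nonadec-16-en-1-yl]cyclohex-4-ene-1,2,3-triol | O[C@@H]1C=CC(OC)(OC)[C@H](O)[C@@]1(O)CCCCCCCCCCCCCCC/C=C/CC
F5 | step 4 | (4R,5R,6R)-4,5,6-trihydroxy-5-[(E)-nonadec-16-en-1-yl]cyclohex-2-en-1-one | O[C@@H]1C=CC(=O)[C@H](O)[C@@]1(O)CCCCCCCCCCCCCCC/C=C/CC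
F6 | step 9 | (1S,2R)-5,5-dimethoxy-1-[(E)-nonadec-16-en-1-yl]cyclohex-3-ene-1,2-diol | O[C@@H]1C=CC(OC)(OC)C[C@@]1(O)CCCCCCCCCCCCCCC/C=C/CC
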